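**Retrosynthetic overview**
- Target ⇐ cleavage of four aryl methyl ethers ⇐ Wolff–Kishner removal of two ring carbonyls ⇐ a bis(3-aryl-2,2,3-trimethylcyclopentanone).
- The strategy rests on the C1′–C2′ bond of each cyclopentane ring, which joins the quaternary stereocentre C1′ (aryl, methyl) to the gem-dimethyl carbon C2′. Both bonds are made together by loss of CO from C2=O of the two 1,3,3-trimethyl-2,4-dioxocyclohexyl rings of a crystalline bis(cyclohexane-1,3-dione).
- That bis-dione ⇐ C-methylation and enol ether hydrolysis ⇐ two aryl–C(quaternary) bonds from a two-fold enantioselective Pd α-arylation of the lithium enolate of 3-ethoxy-2,6-dimethylcyclohex-2-en-1-one with 1,2-bis(3-bromo-4,5-dimethoxyphenyl)ethane.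
- The dibromide ⇐ McMurry coupling and diimide reduction of 3-bromo-4,5-dimethoxybenzaldehyde. The enone ⇐ 2-methylcyclohexane-1,3-dione (O-ethylation, C6-methylation), which carries one carbon of each later gem-dimethyl group from the start, so that only one C-methylation of the dione is needed.
- Ring order: the benzene rings and the six-membered carbocycles are bought. The two cyclopentane rings are the only rings formed, both in the photochemical step, by contraction of the six-membered rings.

Key step: step 8

Assumption: the (S)-enantiomer of the ligand in step 5 is taken to give the (R)-configured quaternary centres; if a trial coupling shows the opposite sense, the antipodal ligand is used with no other change.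

Remark on descriptors: the quaternary centres are (R) as long as a carbonyl carbon (or, in the cyclopentanone, the α-keto CMe2 carbon) outranks the aryl group, and become (S) once the ring ketone is gone. The spatial arrangement does not change from step 5 to the target.

**Route**

Step 1
Reactants: 1 3-bromo-4,5-dimethoxybenzaldehyde (2 equiv)
Product: 3 (E)-1,2-bis(3-bromo-4,5-dimethoxyphenyl)ethene, via titanium pinacolate 2 (not isolated)
Conditions: TiCl4, Zn, THF, reflux
Reagents that add atoms: none
Why: McMurry reductive coupling, in which low-valent titanium made from TiCl4 and Zn joins the two aldehyde carbons to the titanium-bound diolate 2 and deoxygenates it at reflux to the stilbene, while aryl C–Br bonds are inert to the reagent.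

Step 2
Reactants: 3 (E)-1,2-bis(3-bromo-4,5-dimethoxyphenyl)ethene
Product: 4 1,2-bis(3-bromo-4,5-dimethoxyphenyl)ethane
Conditions: 4-methylbenzenesulfonohydrazide, NaOAc, THF/H2O, reflux
Reagents that add atoms: none
Why: Diimide reduction, in which diimide released from the sulfonohydrazide transfers H2 to the C=C bond in a concerted six-centre step and leaves the aryl bromides untouched, which a heterogeneous Pd hydrogenation would put at risk.

Step 3
Reactants: 5 2-methylcyclohexane-1,3-dione
Product: 6 3-ethoxy-2-methylcyclohex-2-en-1-one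
Conditions: EtOH, TsOH (cat.), toluene, reflux, Dean–Stark
Reagents that add atoms: ethanol, CCO
Why: Acid-catalysed enol etherification of a cyclic 1,3-dione with azeotropic removal of water; the dione is symmetric, so only one enol ether can form.

Step 4
Reactants: 6 3-ethoxy-2-methylcyclohex-2-en-1-one; 7 iodomethane
Product: 9 3-ethoxy-2,6-dimethylcyclohex-2-en-1-one (racemic), via lithium enolate 8 (not isolated)
Conditions: LiN(iPr)2, THF, −78 °C; MeI, −78 to 0 °C
Reagents that add atoms: iodomethane, CI
Why: Stork–Danheiser alkylation, that is kinetic α′-deprotonation of the vinylogous ester at C6 and SN2 methylation of the cross-conjugated enolate; the C6 centre is formed racemic and is erased again by enolisation in step 5.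

Step 5
Reactants: 4 1,2-bis(3-bromo-4,5-dimethoxyphenyl)ethane; 9 3-ethoxy-2,6-dimethylcyclohex-2-en-1-one
Product: 12 1,2-bis{5-[(1R)-4-ethoxy-1,3-dimethyl-2-oxocyclohex-3-en-1-yl]-3,4-dimethoxyphenyl}ethane, via lithium enolate 10 (not isolated), via mono-arylated bromide 11 (not isolated)
Conditions: 9 (2.6 equiv), LiN(iPr)2 (2.5 equiv), THF, −78 °C; then 4 (1 equiv), Pd(OAc)2 (10 mol %), (S)-BI-DIME (20 mol %), toluene, 60 °C
Reagents that add atoms: none
Why: Buchwald–Hartwig enantioselective ketone α-arylation, in which each C–Br bond adds oxidatively to zerovalent palladium formed in the flask from Pd(OAc)2, enolate 10 (whose only nucleophilic carbon is C6) transmetalates, and C–C reductive elimination inside the pocket of the bulky P-stereogenic monophosphine should set each quaternary centre (R) under catalyst control; because the two ends are set independently, the minor sense of induction ends up mostly in the meso isomer, which is removed by crystallisation at 14.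

Step 6
Reactants: 12 1,2-bis{5-[(1R)-4-ethoxy-1,3-dimethyl-2-oxocyclohex-3-en-1-yl]-3,4-dimethoxyphenyl}ethane
Product: 13 1,2-bis{5-[(1R)-1,3-dimethyl-2,4-dioxocyclohexyl]-3,4-dimethoxyphenyl}ethane (C3 of each ring unassigned, largely enolised)
Conditions: 2 M HCl, THF, 40 °C
Reagents that add atoms: water, O
Why: Acid hydrolysis of the vinylogous ester (C-protonation of the enol ether, addition of water, loss of ethanol) frees both 1,3-diones, and the quaternary centres carry no α-hydrogen and cannot epimerise.

Step 7
Reactants: 13 1,2-bis{5-[(1R)-1,3-dimethyl-2,4-dioxocyclohexyl]-3,4-dimethoxyphenyl}ethane; 7 iodomethane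
Product: 14 1,2-bis{3,4-dimethoxy-5-[(1R)-1,3,3-trimethyl-2,4-dioxocyclohexyl]phenyl}ethane
Conditions: MeI, K2CO3, acetone, reflux; recrystallisation to a single stereoisomer
Reagents that add atoms: iodomethane, CI
Why: C-Alkylation of the 2-methyl-1,3-dione enolate with the soft electrophile iodomethane (the reaction used to make 2,2-dimethylcyclohexane-1,3-dione) makes C3 of each ring quaternary, the weak non-nucleophilic base spares the non-enolisable product from retro-Claisen opening, and any O-methyl enol ether is returned to 13 under the conditions of step 6.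

Step 8
Reactants: 14 1,2-bis{3,4-dimethoxy-5-[(1R)-1,3,3-trimethyl-2,4-dioxocyclohexyl]phenyl}ethane
Product: 16 1,2-bis{3,4-dimethoxy-5-[(1R)-1,2,2-trimethyl-3-oxocyclopentyl]phenyl}ethane, via mono-contracted ketone 15 (not isolated)
Conditions: hν (medium-pressure Hg lamp, Pyrex, λ > 290 nm), finely ground crystals of 14 suspended in H2O with sodium dodecyl sulfate (below its critical micelle concentration), 15–20 °C, N2
Reagents that add atoms: none
Why: Excitation of the dione chromophore leads to Norrish α-cleavage at the carbonyl flanked by the two quaternary carbons (C2 of each 1,3,3-trimethyl-2,4-dioxocyclohexyl ring), giving a tertiary benzylic radical at C1 and an acyl radical; loss of CO then leaves a 1,5-biradical whose second centre, the CMe2 carbon, is an α-keto radical stabilised by the remaining ring carbonyl, and radical–radical combination forms the C1′–C2′ bond. The closest known reaction type is the solid-state photodecarbonylation of crystalline cyclohexanones whose two α-carbons are fully substituted and radical-stabilised, which gives vicinal quaternary carbons with retention; it is applied here to two such rings in one molecule, so that 15 is passed on the way. Each five-membered ring closes by intramolecular combination of the two ends of a 1,5-biradical, a ring contraction of the cyclohexanedione by extrusion of one carbon and not a polar cyclisation. No stereocentre is created: the existing centre at C1′ becomes a planar benzylic radical for the lifetime of the biradical, and its configuration is preserved because the lattice allows neither rotation about the ring bonds nor diffusion before the radical pair collapses. The step needs site selectivity for C2=O over the second ring carbonyl, which is secured because only C2=O can shed CO between two stabilised tertiary radicals (cleavage beside the other carbonyl would have to expel CO towards an unstabilised primary radical and simply recloses), and it needs combination in place of disproportionation and stereorandomisation, which is secured by running the reaction in enantiopure crystals of 14 kept below their melting point as a suspension.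

Step 9
Reactants: 16 1,2-bis{3,4-dimethoxy-5-[(1R)-1,2,2-trimethyl-3-oxocyclopentyl]phenyl}ethane
Product: 18 1,2-bis{3,4-dimethoxy-5-[(1S)-1,2,2-trimethylcyclopentyl]phenyl}ethane, via bis-hydrazone 17 (not isolated)
Conditions: N2H4·H2O, KOH, diethylene glycol, 130 °C then 200 °C
Reagents that add atoms: none
Why: Wolff–Kishner reduction in the Huang–Minlon form, in which each ketone condenses to the hydrazone 17 that under hydroxide at 200 °C tautomerises and loses N2 to leave a CH2 group; the quaternary centres have no acidic hydrogen, and any partial loss of O-methyl groups is harmless because step 10 removes them all.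

Step 10
Reactants: 18 1,2-bis{3,4-dimethoxy-5-[(1S)-1,2,2-trimethylcyclopentyl]phenyl}ethane
Product: 20 5,5′-(ethane-1,2-diyl)bis{3-[(1S)-1,2,2-trimethylcyclopentyl]benzene-1,2-diol} (CNP0144189.1), via bis(bromoborole) 19 (not isolated)
Conditions: BBr3, CH2Cl2, −78 to 20 °C; then H2O (degassed)
Reagents that add atoms: none
Why: Lewis acid cleavage of aryl methyl ethers, in which BBr3 binds each ether oxygen, bromide removes the methyl group by SN2 as bromomethane, and water hydrolyses the catechol bromoborates 19 to the free bis-catechol.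

**Compound list**
1 | 3-bromo-4,5-dimethoxybenzaldehyde | COc1cc(C=O)cc(Br)c1OC | starting material
2 | 1,2-bis(3-bromo-4,5-dimethoxyphenyl)ethane-1,2-diol, present as its titanium diolate (SMILES of the free diol) | COc1cc(C(O)C(O)c2cc(OC)c(OC)c(Br)c2)cc(Br)c1OC | intermediate
3 | (E)-1,2-bis(3-bromo-4,5-dimethoxyphenyl)ethene | COc1cc(/C=C/c2cc(OC)c(OC)c(Br)c2)cc(Br)c1OC | intermediate
4 | 1,2-bis(3-bromo-4,5-dimethoxyphenyl)ethane | COc1cc(CCc2cc(OC)c(OC)c(Br)c2)cc(Br)c1OC | intermediate
5 | 2-methylcyclohexane-1,3-dione | CC1C(=O)CCCC1=O | starting material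
6 | 3-ethoxy-2-methylcyclohex-2-en-1-one | CCOC1=C(C)C(=O)CCC1 | intermediate
7 | iodomethane | CI | starting material
8 | lithium 5-ethoxy-6-methylcyclohexa-1,5-dien-1-olate (enolate of 6) | [Li+].CCOC1=C(C)C([O-])=CCC1 | intermediate
9 | 3-ethoxy-2,6-dimethylcyclohex-2-en-1-one (racemic) | CCOC1=C(C)C(=O)C(C)CC1 | intermediate
10 | lithium 5-ethoxy-2,6-dimethylcyclohexa-1,5-dien-1-olate (enolate of 9) | [Li+].CCOC1=C(C)C([O-])=C(C)CC1 | intermediate
11 | 1-(3-bromo-4,5-dimethoxyphenyl)-2-{5-[(1R)-4-ethoxy-1,3-dimethyl-2-oxocyclohex-3-en-1-yl]-3,4-dimethoxyphenyl}ethane | COc1cc(CCc2cc(OC)c(OC)c(Br)c2)cc([C@@]2(C)CCC(OCC)=C(C)C2=O)c1OC | intermediate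
12 | 1,2-bis{5-[(1R)-4-ethoxy-1,3-dimethyl-2-oxocyclohex-3-en-1-yl]-3,4-dimethoxyphenyl}ethane | COc1cc(CCc2cc(OC)c(OC)c([C@@]3(C)CCC(OCC)=C(C)C3=O)c2)cc([C@@]2(C)CCC(OCC)=C(C)C2=O)c1OC | intermediate
13 | 1,2-bis{5-[(1R)-1,3-dimethyl-2,4-dioxocyclohexyl]-3,4-dimethoxyphenyl}ethane (C3 of each ring unassigned) | COc1cc(CCc2cc(OC)c(OC)c([C@@]3(C)CCC(=O)C(C)C3=O)c2)cc([C@@]2(C)CCC(=O)C(C)C2=O)c1OC | intermediate
14 | 1,2-bis{3,4-dimethoxy-5-[(1R)-1,3,3-trimethyl-2,4-dioxocyclohexyl]phenyl}ethane | COc1cc(CCc2cc(OC)c(OC)c([C@@]3(C)CCC(=O)C(C)(C)C3=O)c2)cc([C@@]2(C)CCC(=O)C(C)(C)C2=O)c1OC | intermediate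
15 | 1-{3,4-dimethoxy-5-[(1R)-1,3,3-trimethyl-2,4-dioxocyclohexyl]phenyl}-2-{3,4-dimethoxy-5-[(1R)-1,2,2-trimethyl-3-oxocyclopentyl]phenyl}ethane | COc1cc(CCc2cc(OC)c(OC)c([C@@]3(C)CCC(=O)C3(C)C)c2)cc([C@@]2(C)CCC(=O)C(C)(C)C2=O)c1OC | intermediate
16 | 1,2-bis{3,4-dimethoxy-5-[(1R)-1,2,2-trimethyl-3-oxocyclopentyl]phenyl}ethane | COc1cc(CCc2cc(OC)c(OC)c([C@@]3(C)CCC(=O)C3(C)C)c2)cc([C@@]2(C)CCC(=O)C2(C)C)c1OC | intermediate
17 | bis-hydrazone of 16 (both ring C=O as C=N–NH2, quaternary centres unchanged) | COc1cc(CCc2cc(OC)c(OC)c([C@@]3(C)CCC(=NN)C3(C)C)c2)cc([C@@]2(C)CCC(=NN)C2(C)C)c1OC | intermediate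
18 | 1,2-bis{3,4-dimethoxy-5-[(1S)-1,2,2-trimethylcyclopentyl]phenyl}ethane | COc1cc(CCc2cc(OC)c(OC)c([C@@]3(C)CCCC3(C)C)c2)cc([C@@]2(C)CCCC2(C)C)c1OC | intermediate
19 | bis(2-bromo-1,3,2-benzodioxaborole) in which each catechol unit of 20 is bridged by B–Br | BrB1Oc2cc(CCc3cc4OB(Br)Oc4c([C@@]4(C)CCCC4(C)C)c3)cc([C@@]3(C)CCCC3(C)C)c2O1 | intermediate
20 | 5,5′-(ethane-1,2-diyl)bis{3-[(1S)-1,2,2-trimethylcyclopentyl]benzene-1,2-diol} | CC1(C)CCC[C@]1(C)c1cc(CCc2cc(O)c(O)c([C@@]3(C)CCCC3(C)C)c2)cc(O)c1O | target

**Step count**
Total: 10 steps. Longest linear sequence: 8 steps (steps 1, 2, 5–10; the branch through steps 3, 4, 5–10 is equally long).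

**Steps most likely to fail**

1. Step 8. The lattice may lose control: the crystal may soften or turn amorphous as the first ring of each molecule contracts and 15 accumulates. The benzylic radical of the second ring could then rotate before it recombines, which would scramble the configuration, or the radical pair could disproportionate to ring-opened alkenes. 14 may also fail to crystallise at all.
Fallback: the monomer is contracted first, so that each crystal has to sustain only one decarbonylation, and the two halves are joined afterwards. It sets out from 1. NaBH4 in MeOH gives (3-bromo-4,5-dimethoxyphenyl)methanol F1, and TBSCl/imidazole gives its tert-butyldimethylsilyl ether F2. Coupling of F2 with enolate 10 under the catalyst of step 5 gives (6R)-6-[5-({[tert-butyl(dimethyl)silyl]oxy}methyl)-2,3-dimethoxyphenyl]-3-ethoxy-2,6-dimethylcyclohex-2-en-1-one F3. 2 M HCl in THF cleaves the enol ether and the silyl ether to (4R)-4-[5-(hydroxymethyl)-2,3-dimethoxyphenyl]-2,4-dimethylcyclohexane-1,3-dione F4, and MeI/K2CO3 gives (4R)-4-[5-(hydroxymethyl)-2,3-dimethoxyphenyl]-2,2,4-trimethylcyclohexane-1,3-dione F5. F5 is recrystallised to enantiopurity and irradiated as crystals under the conditions of step 8 to (3R)-3-[5-(hydroxymethyl)-2,3-dimethoxyphenyl]-2,2,3-trimethylcyclopentan-1-one F6. Wolff–Kishner reduction gives {3,4-dimethoxy-5-[(1S)-1,2,2-trimethylcyclopentyl]phenyl}methanol F7, and PBr3 in CH2Cl2 gives 5-(bromomethyl)-1,2-dimethoxy-3-[(1S)-1,2,2-trimethylcyclopentyl]benzene F8. Wurtz-type homocoupling of F8 with Mg (0.5 equiv) in THF forms the central CH2–CH2 bond and returns to the route at 18.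

2. Step 5. Facial discrimination in the reductive elimination may be poor, and the second coupling may stall: with the ortho-methoxy aryl group, β-hydride elimination from the C-bound palladium enolate (ending in hydrodebromination) can compete with formation of the quaternary carbon.
Fallback: the quaternary centres are set by enamine catalysis and the six-membered rings are closed afterwards. It sets out from 4. Suzuki–Miyaura coupling with vinylboronic acid pinacol ester (PdCl2(dppf), K2CO3, dioxane/H2O) gives 1,2-bis(3-ethenyl-4,5-dimethoxyphenyl)ethane F9. Branched-selective hydroformylation (Rh(acac)(CO)2, PPh3, CO/H2) gives 1,2-bis[3,4-dimethoxy-5-(1-oxopropan-2-yl)phenyl]ethane F10 as a stereoisomer mixture. Michael addition of the α-aryl aldehyde to pent-1-en-3-one through its enamine with a proline-derived N-arylsulfonyl carboxamide catalyst (enantiomer chosen for the (R) centres) gives 1,2-bis{3,4-dimethoxy-5-[(2R)-2-methyl-1,5-dioxoheptan-2-yl]phenyl}ethane F11. Intramolecular aldol addition of the ethyl ketone to the non-enolisable aldehyde (catalytic KOH, MeOH, 0 °C) gives 1,2-bis{5-[(1R)-2-hydroxy-1,3-dimethyl-4-oxocyclohexyl]-3,4-dimethoxyphenyl}ethane F12, and Dess–Martin oxidation of the ketol returns to the route at 13.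

3. Step 9. Hydrazone formation at the carbonyl next to the gem-dimethyl carbon may be incomplete, and azines may form at 200 °C, so that one or both ketones survive.
Fallback: the oxygen is removed by a radical deoxygenation. It sets out from 16. LiAlH4 in THF gives the bis-alcohol F13 (both ring C=O reduced to CH–OH, quaternary centres unchanged, carbinol configuration immaterial). NaH, CS2 and then MeI give the bis(S-methyl xanthate) F14, and Barton–McCombie reduction (Bu3SnH, AIBN, toluene, reflux) returns to the route at 18.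

**Further compounds**
F1 | step 8 | (3-bromo-4,5-dimethoxyphenyl)methanol | COc1cc(CO)cc(Br)c1OC
F2 | step 8 | [(3-bromo-4,5-dimethoxyphenyl)methoxy](tert-butyl)dimethylsilane | COc1cc(CO[Si](C)(C)C(C)(C)C)cc(Br)c1OC
F3 | step 8 | (6R)-6-[5-({[tert-butyl(dimethyl)silyl]oxy}methyl)-2,3-dimethoxyphenyl]-3-ethoxy-2,6-dimethylcyclohex-2-en-1-one | COc1cc(CO[Si](C)(C)C(C)(C)C)cc([C@@]2(C)CCC(OCC)=C(C)C2=O)c1OC
F4 | step 8 | (4R)-4-[5-(hydroxymethyl)-2,3-dimethoxyphenyl]-2,4-dimethylcyclohexane-1,3-dione | COc1cc(CO)cc([C@@]2(C)CCC(=O)C(C)C2=O)c1OC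
F5 | step 8 | (4R)-4-[5-(hydroxymethyl)-2,3-dimethoxyphenyl]-2,2,4-trimethylcyclohexane-1,3-dione | COc1cc(CO)cc([C@@]2(C)CCC(=O)C(C)(C)C2=O)c1OC
F6 | step 8 | (3R)-3-[5-(hydroxymethyl)-2,3-dimethoxyphenyl]-2,2,3-trimethylcyclopentan-1-one | COc1cc(CO)cc([C@@]2(C)CCC(=O)C2(C)C)c1OC
F7 | step 8 | {3,4-dimethoxy-5-[(1S)-1,2,2-trimethylcyclopentyl]phenyl}methanol | COc1cc(CO)cc([C@@]2(C)CCCC2(C)C)c1OC
F8 | step 8 | 5-(bromomethyl)-1,2-dimethoxy-3-[(1S)-1,2,2-trimethylcyclopentyl]benzene | COc1cc(CBr)cc([C@@]2(C)CCCC2(C)C)c1OC
F9 | step 5 | 1,2-bis(3-ethenyl-4,5-dimethoxyphenyl)ethane | COc1cc(CCc2cc(OC)c(OC)c(C=C)c2)cc(C=C)c1OC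
F10 | step 5 | 1,2-bis[3,4-dimethoxy-5-(1-oxopropan-2-yl)phenyl]ethane (stereoisomer mixture) | COc1cc(CCc2cc(OC)c(OC)c(C(C)C=O)c2)cc(C(C)C=O)c1OC
F11 | step 5 | 1,2-bis{3,4-dimethoxy-5-[(2R)-2-methyl-1,5-dioxoheptan-2-yl]phenyl}ethane | COc1cc(CCc2cc(OC)c(OC)c([C@](C)(C=O)CCC(=O)CC)c2)cc([C@](C)(C=O)CCC(=O)CC)c1OC
F12 | step 5 | 1,2-bis{5-[(1R)-2-hydroxy-1,3-dimethyl-4-oxocyclohexyl]-3,4-dimethoxyphenyl}ethane (carbinol and C3 centres as formed) | COc1cc(CCc2cc(OC)c(OC)c([C@@]3(C)CCC(=O)C(C)C3O)c2)cc([C@@]2(C)CCC(=O)C(C)C2O)c1OC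
F13 | step 9 | bis-alcohol from 16 (ring C=O reduced to CH–OH, quaternary centres unchanged) | COc1cc(CCc2cc(OC)c(OC)c([C@@]3(C)CCC(O)C3(C)C)c2)cc([C@@]2(C)CCC(O)C2(C)C)c1OC
F14 | step 9 | bis(S-methyl xanthate) of F13 | COc1cc(CCc2cc(OC)c(OC)c([C@@]3(C)CCC(OC(=S)SC)C3(C)C)c2)cc([C@@]2(C)CCC(OC(=S)SC)C2(C)C)c1OC
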